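**Plan**

- Retrosynthesis: the two ring B benzyl ethers and the O-methyl group at C3 are removed first, then the C3–O bond (back to a flavanone), then the C2–C3 bond, which opens ring C to a diazomethyl ketone on ring A carrying an O-benzyl ether. The last cuts are the O1–CH2 ether bond and the C3–N2 bond.
- Enabling feature: C2 is bonded to O1 and to the ring B aryl group, so in the open benzyl aryl ether its two C–H bonds are both α-oxygenated and benzylic, and they lie in a 1,6-relationship to a carbene centred on C3.
- Forward: a ring A methyl ketone and a ring B benzylic bromide are joined through O1, the methyl ketone is converted to the diazo ketone, and ring C (the only ring built) closes in the C–H insertion. Oxygenation and methylation at C3 and debenzylation complete the molecule.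
- Stereochemistry: C2 is set by the chiral divalent rhodium carboxylate in the insertion. C3 is set relative to C2 when the derived enol silane is oxidised on the face away from the aryl group, giving the 2,3-trans (2R,3R) arrangement.

Key step: step 7

Assumption: one antipode of Rh2(PTTL)4, dirhodium tetrakis[N-phthaloyl-tert-leucinate], is taken to give the (2S) sense at C2; which one is to be established in a trial run.

**Route**

Step 1
Reactants: 1 3,4,5-trimethoxyphenol
Product: 2 1-(6-hydroxy-2,3,4-trimethoxyphenyl)ethanone
Conditions: AcOH, BF3·OEt2, 85 °C; then H2O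
Reagents that add atoms: acetic acid CC(=O)O
Why: Friedel–Crafts acylation (possibly through the O-acetate and a Fries shift) can only take place at the two equivalent free positions ortho to the hydroxyl group of this electron-rich phenol, and the product is held as a boron chelate that resists a second acylation.

Step 2
Reactants: 3 methyl 3,5-dihydroxy-4-methoxybenzoate
Product: 4 methyl 3,5-bis(benzyloxy)-4-methoxybenzoate
Conditions: BnBr, K2CO3, DMF, 60 °C
Reagents that add atoms: benzyl bromide BrCc1ccccc1
Why: Williamson ether synthesis on both phenols, with benzyl chosen because it is inert to the carbonate, amide base, silyl triflate, dioxirane and oxonium salt used later and leaves at the end under neutral hydrogenolysis.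

Step 3
Reactants: 4 methyl 3,5-bis(benzyloxy)-4-methoxybenzoate
Product: 5 [3,5-bis(benzyloxy)-4-methoxyphenyl]methanol
Conditions: LiAlH4, THF, 0 °C
Reagents that add atoms: none
Why: Hydride reduction of the ester to the primary benzylic alcohol, to which aryl benzyl and aryl methyl ethers are inert.

Step 4
Reactants: 5 [3,5-bis(benzyloxy)-4-methoxyphenyl]methanol
Product: 6 1,3-bis(benzyloxy)-5-(bromomethyl)-2-methoxybenzene
Conditions: PBr3, CH2Cl2, 0 °C
Reagents that add atoms: phosphorus tribromide BrP(Br)Br
Why: Bromination of a primary benzylic alcohol through its phosphite ester (SN2 by bromide) is fast at 0 °C and does not touch the aryl ethers.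

Step 5
Reactants: 2 1-(6-hydroxy-2,3,4-trimethoxyphenyl)ethanone; 6 1,3-bis(benzyloxy)-5-(bromomethyl)-2-methoxybenzene
Product: 7 1-[2-{[3,5-bis(benzyloxy)-4-methoxyphenyl]methoxy}-4,5,6-trimethoxyphenyl]ethanone
Conditions: K2CO3, DMF, 60 °C
Reagents that add atoms: none
Why: Williamson O-alkylation of a hydrogen-bonded ortho-acyl phenol with a reactive benzylic bromide is standard for 2-hydroxyacetophenones, and carbonate does not enolise the ketone, so only O1 is alkylated.

Step 6
Reactants: 7 1-[2-{[3,5-bis(benzyloxy)-4-methoxyphenyl]methoxy}-4,5,6-trimethoxyphenyl]ethanone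
Product: 9 2-diazo-1-[2-{[3,5-bis(benzyloxy)-4-methoxyphenyl]methoxy}-4,5,6-trimethoxyphenyl]ethanone, via trifluoroacetyl ketone 8 (not isolated)
Conditions: LiN(SiMe3)2, THF, −78 °C; CF3CO2CH2CF3, −78 °C; acidic extraction, then directly MsN3, Et3N, H2O, MeCN, rt
Reagents that add atoms: methanesulfonyl azide CS(=O)(=O)N=[N+]=[N-] (the two nitrogen atoms of 9); 2,2,2-trifluoroethyl trifluoroacetate FC(F)(F)COC(=O)C(F)(F)F (the trifluoroacetyl group of 8 only)
Why: Detrifluoroacetylative diazo transfer, a variant of the Regitz diazo transfer: the lithium enolate of the methyl ketone is C-trifluoroacetylated to the activated 1,3-diketone 8, which takes the diazo group from the sulfonyl azide and loses the trifluoroacetyl group as the N-sulfonyl amide, so no acid chloride of a hindered, acid-sensitive benzoic acid is needed.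

Step 7
Reactants: 9 2-diazo-1-[2-{[3,5-bis(benzyloxy)-4-methoxyphenyl]methoxy}-4,5,6-trimethoxyphenyl]ethanone
Product: 10 (2S)-2-[3,5-bis(benzyloxy)-4-methoxyphenyl]-5,6,7-trimethoxychroman-4-one
Conditions: Rh2(PTTL)4 (2 mol %, antipode chosen for the 2S configuration of 10), CH2Cl2, −10 °C to rt, slow addition of 9 at high dilution
Reagents that add atoms: none
Why: The divalent rhodium carboxylate expels N2 from 9 to give an electrophilic rhodium carbene at C3, which takes one of the two enantiotopic benzylic hydrogens of the O1–CH2–aryl group through a concerted, hydride-transfer-like three-centre transition state and forms the C2–C3 bond. The closest known reaction type is the intramolecular C–H insertion of 2-alkoxyphenyl diazomethyl ketones under chiral dirhodium carboxylate catalysis, which gives 2-substituted chroman-4-ones. Ring C closes as a six-membered ring by a formal 1,6-insertion, C3 bonding to the carbon next to O1. The only new stereocentre, C2, is under catalyst control: the chiral N-phthaloyl-tert-leucinate ligands around the carbene decide which of the two hydrogens is reached. The step needs insertion at the benzylic CH2 to win over oxonium ylide formation at O1 (followed by 1,2-benzyl shift to a benzofuranone) and over insertion into the methoxy group on the other side of the ketone; the double activation of the C2–H bonds by O1 and the ring B aryl group, the weak donor character of an aryl ether oxygen conjugated to the ketone, and the bulky carboxylate ligands should secure this.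

Step 8
Reactants: 10 (2S)-2-[3,5-bis(benzyloxy)-4-methoxyphenyl]-5,6,7-trimethoxychroman-4-one
Product: 11 (2S)-2-[3,5-bis(benzyloxy)-4-methoxyphenyl]-5,6,7-trimethoxy-4-(trimethylsilyloxy)-2H-chromene
Conditions: TMSOTf, Et3N, CH2Cl2, 0 °C, dark; non-aqueous work-up, used without chromatography
Reagents that add atoms: trimethylsilyl trifluoromethanesulfonate C[Si](C)(C)OS(=O)(=O)C(F)(F)F
Why: Soft enolisation with a silyl triflate and an amine gives the silyl enol ether without a free enolate, which avoids the base-induced β-elimination that would open ring C to a chalcone and racemise C2.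

Step 9
Reactants: 11 (2S)-2-[3,5-bis(benzyloxy)-4-methoxyphenyl]-5,6,7-trimethoxy-4-(trimethylsilyloxy)-2H-chromene
Product: 13 (2R,3R)-2-[3,5-bis(benzyloxy)-4-methoxyphenyl]-3-hydroxy-5,6,7-trimethoxychroman-4-one, via silyloxy epoxide 12 (not isolated)
Conditions: DMDO (acetone solution), CH2Cl2, −40 to 0 °C; then aq. citric acid, THF, 0 °C
Reagents that add atoms: dimethyldioxirane CC1(C)OO1
Why: Rubottom oxidation: the dioxirane epoxidises the electron-rich enol ether on the face opposite the C2 aryl group and acid opening of the silyloxy epoxide 12 with loss of the silyl group gives the α-hydroxy ketone, so C3 is set trans to the aryl group by substrate control (the C2 descriptor changes from S to R only because C3 now outranks the aryl carbon).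

Step 10
Reactants: 13 (2R,3R)-2-[3,5-bis(benzyloxy)-4-methoxyphenyl]-3-hydroxy-5,6,7-trimethoxychroman-4-one
Product: 14 (2R,3R)-2-[3,5-bis(benzyloxy)-4-methoxyphenyl]-3,5,6,7-tetramethoxychroman-4-one
Conditions: Me3OBF4, 1,8-bis(dimethylamino)naphthalene, 4 Å molecular sieves, CH2Cl2, rt
Reagents that add atoms: trimethyloxonium tetrafluoroborate C[O+](C)C.F[B-](F)(F)F
Why: O-methylation of a base-sensitive secondary alcohol with Meerwein's salt buffered by a non-nucleophilic amine proceeds without enolate formation, so C3 is not epimerised and ring C is not opened.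

Step 11
Reactants: 14 (2R,3R)-2-[3,5-bis(benzyloxy)-4-methoxyphenyl]-3,5,6,7-tetramethoxychroman-4-one
Product: 15 (2R,3R)-2-(3,5-dihydroxy-4-methoxyphenyl)-3,5,6,7-tetramethoxychroman-4-one
Conditions: H2 (1 atm), 10% Pd/C, EtOAc, rt
Reagents that add atoms: none
Why: Catalytic hydrogenolysis of the two primary benzyl aryl ethers under neutral conditions should be much faster than cleavage of the cyclic secondary C2–O1 bond or reduction of the hindered aryl ketone, so both stereocentres are kept.

**Compound list**

1 | 3,4,5-trimethoxyphenol | COc1cc(O)cc(OC)c1OC | starting material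
2 | 1-(6-hydroxy-2,3,4-trimethoxyphenyl)ethanone (2'-hydroxy-4',5',6'-trimethoxyacetophenone) | CC(=O)c1c(O)cc(OC)c(OC)c1OC | intermediate
3 | methyl 3,5-dihydroxy-4-methoxybenzoate | COC(=O)c1cc(O)c(OC)c(O)c1 | starting material
4 | methyl 3,5-bis(benzyloxy)-4-methoxybenzoate | COC(=O)c1cc(OCc2ccccc2)c(OC)c(OCc2ccccc2)c1 | intermediate
5 | [3,5-bis(benzyloxy)-4-methoxyphenyl]methanol | OCc1cc(OCc2ccccc2)c(OC)c(OCc2ccccc2)c1 | intermediate
6 | 1,3-bis(benzyloxy)-5-(bromomethyl)-2-methoxybenzene | BrCc1cc(OCc2ccccc2)c(OC)c(OCc2ccccc2)c1 | intermediate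
7 | 1-[2-{[3,5-bis(benzyloxy)-4-methoxyphenyl]methoxy}-4,5,6-trimethoxyphenyl]ethanone | CC(=O)c1c(OCc2cc(OCc3ccccc3)c(OC)c(OCc3ccccc3)c2)cc(OC)c(OC)c1OC | intermediate
8 | 1-[2-{[3,5-bis(benzyloxy)-4-methoxyphenyl]methoxy}-4,5,6-trimethoxyphenyl]-4,4,4-trifluorobutane-1,3-dione (formed in the flask, drawn as the diketone) | O=C(CC(=O)C(F)(F)F)c1c(OCc2cc(OCc3ccccc3)c(OC)c(OCc3ccccc3)c2)cc(OC)c(OC)c1OC | intermediate
9 | 2-diazo-1-[2-{[3,5-bis(benzyloxy)-4-methoxyphenyl]methoxy}-4,5,6-trimethoxyphenyl]ethanone | [N-]=[N+]=CC(=O)c1c(OCc2cc(OCc3ccccc3)c(OC)c(OCc3ccccc3)c2)cc(OC)c(OC)c1OC | intermediate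
10 | (2S)-2-[3,5-bis(benzyloxy)-4-methoxyphenyl]-5,6,7-trimethoxychroman-4-one | COc1cc2c(c(OC)c1OC)C(=O)C[C@@H](c1cc(OCc3ccccc3)c(OC)c(OCc3ccccc3)c1)O2 | intermediate
11 | (2S)-2-[3,5-bis(benzyloxy)-4-methoxyphenyl]-5,6,7-trimethoxy-4-(trimethylsilyloxy)-2H-chromene | COc1cc2c(c(OC)c1OC)C(O[Si](C)(C)C)=C[C@@H](c1cc(OCc3ccccc3)c(OC)c(OCc3ccccc3)c1)O2 | intermediate
12 | 3,4-epoxide of 11 (4-trimethylsilyloxy-3,4-epoxychroman, oxirane oxygen on the face opposite the C2 aryl group; formed in the flask) | COc1cc2c(c(OC)c1OC)[C@]3(O[Si](C)(C)C)O[C@@H]3[C@@H](c1cc(OCc4ccccc4)c(OC)c(OCc4ccccc4)c1)O2 | intermediate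
13 | (2R,3R)-2-[3,5-bis(benzyloxy)-4-methoxyphenyl]-3-hydroxy-5,6,7-trimethoxychroman-4-one (2,3-trans) | COc1cc2c(c(OC)c1OC)C(=O)[C@H](O)[C@@H](c1cc(OCc3ccccc3)c(OC)c(OCc3ccccc3)c1)O2 | intermediate
14 | (2R,3R)-2-[3,5-bis(benzyloxy)-4-methoxyphenyl]-3,5,6,7-tetramethoxychroman-4-one (2,3-trans) | COc1cc2c(c(OC)c1OC)C(=O)[C@H](OC)[C@@H](c1cc(OCc3ccccc3)c(OC)c(OCc3ccccc3)c1)O2 | intermediate
15 | (2R,3R)-2-(3,5-dihydroxy-4-methoxyphenyl)-3,5,6,7-tetramethoxychroman-4-one (2,3-trans) | COc1cc2c(c(OC)c1OC)C(=O)[C@H](OC)[C@@H](c1cc(O)c(OC)c(O)c1)O2 | target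

**Step count**

Total: 11 steps. Longest linear sequence: 10 steps (3 to 15 through steps 2 to 11); step 1 is a one-step side branch that joins at step 5.

**Steps most likely to fail**

1. Step 7. The carbene may be diverted: attack of the O1 lone pair to an oxonium ylide followed by 1,2-migration of the benzyl group, insertion into the methoxy group ortho to the ketone, carbene dimerisation, or weak discrimination between the two enantiotopic hydrogens. The fallback uses no carbene; it sets out from 2 and 5 and returns at 13, so that steps 6 to 9 are not needed.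
   - 2 is protected (MOMCl, NaH, DMF) as 1-[2-(methoxymethoxy)-4,5,6-trimethoxyphenyl]ethanone F1.
   - 5 is oxidised with MnO2 in CH2Cl2 to 3,5-bis(benzyloxy)-4-methoxybenzaldehyde F2.
   - Claisen–Schmidt condensation of the two (KOH, EtOH, rt) gives the chalcone (E)-3-[3,5-bis(benzyloxy)-4-methoxyphenyl]-1-[2-(methoxymethoxy)-4,5,6-trimethoxyphenyl]prop-2-en-1-one F3.
   - Juliá–Colonna epoxidation (poly-L-leucine, urea–H2O2, DBU, THF) should give the epoxy ketone [(2R,3S)-3-[3,5-bis(benzyloxy)-4-methoxyphenyl]oxiran-2-yl][2-(methoxymethoxy)-4,5,6-trimethoxyphenyl]methanone F4.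
   - HCl in MeOH at 50 °C removes the acetal, and the freed phenol opens the oxirane at the benzylic carbon with inversion (6-endo), which should give the trans compound 13.

2. Step 8. Ring C may open at the benzylic C2–O1 bond while the ketone is activated by the silyl triflate, or the 2H-chromene may undergo reversible electrocyclic opening under heat or light; either process erodes the configuration at C2. The labile enol ether may also hydrolyse back to 10. The fallback goes from 10 directly to 13 by enolate hydroxylation (Davis oxidation): KN(SiMe3)2, THF, −78 °C, then 2-(phenylsulfonyl)-3-phenyloxaziridine, quenched cold with AcOH. The oxidant should approach the potassium enolate on the face away from the aryl group, and step 9 is skipped. No compound outside the list is made (F0).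

3. Step 10. Methyl transfer to the hindered, hydrogen-bonded hydroxyl group may be slow, leaving time for amine-induced enolisation with epimerisation at C3 or β-elimination of the O1 phenoxide. The fallback replaces alkylation under base with acid-catalysed methyl transfer from a diazoalkane: TMSCHN2, aq. HBF4, CH2Cl2, 0 °C, from 13 to 14, with no base present. No compound outside the list is made (F0).

**Further compounds**

F1 | step 7 | 1-[2-(methoxymethoxy)-4,5,6-trimethoxyphenyl]ethanone | CC(=O)c1c(OCOC)cc(OC)c(OC)c1OC
F2 | step 7 | 3,5-bis(benzyloxy)-4-methoxybenzaldehyde | O=Cc1cc(OCc2ccccc2)c(OC)c(OCc2ccccc2)c1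
F3 | step 7 | (E)-3-[3,5-bis(benzyloxy)-4-methoxyphenyl]-1-[2-(methoxymethoxy)-4,5,6-trimethoxyphenyl]prop-2-en-1-one | COCOc1cc(OC)c(OC)c(OC)c1C(=O)/C=C/c1cc(OCc2ccccc2)c(OC)c(OCc2ccccc2)c1
F4 | step 7 | [(2R,3S)-3-[3,5-bis(benzyloxy)-4-methoxyphenyl]oxiran-2-yl][2-(methoxymethoxy)-4,5,6-trimethoxyphenyl]methanone | COCOc1cc(OC)c(OC)c(OC)c1C(=O)[C@@H]1O[C@H]1c1cc(OCc2ccccc2)c(OC)c(OCc2ccccc2)c1
F0 | step 8 | none | none
F0 | step 10 | none | none
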